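A direct plan would build ring B (the pyranone) first and ring A (the benzene) last: 2-(prop-2-yn-1-yl)malonyl dichloride A1 and the (S)-configured silyl enol ether A2
would be annulated to the propargyl pyranone A3, O-benzylation and acyl Sonogashira coupling would give the ynone A4, and Diels–Alder addition of the silyloxydiene A5
with aromatisation would give the tribenzyl ether A6 for a last debenzylation. Its weakest steps would be: (i) the cycloaddition–aromatisation that makes the benzene ring,
because the whole substitution pattern of ring A would rest on the polarisation of one ynone towards a labile, oxygen-laden diene, at 110 °C, on the most advanced material;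
(ii) the acylation of the terminal alkyne to a skipped ynone, because its CH2 between pyranone and ynone would be doubly activated and could slip to the allene under amine
and copper; (iii) the run-up, because some eleven steps would go into two simple partners and add little complexity before the hardest ring closure is tested.

**Plan of the new route**
Ring A (C1' CH2, C2' acetyl, C3' OH, C4' OH, C5' OMe, C6' H) is bought, not built. Stripped of the acetyl group and with O3' and O4' methylated it is a 3,4,5-trimethoxybenzyl
group with a mirror plane through C1' and C4': C2' and C6' are the same carbon, and the acetyl C=O, O3' and O4' lie in one unbroken chelation path that ends before O5'.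
The retrosynthesis cuts O3'–CH3 and O4'–CH3, then C2'–acetyl, then ring B (O1, C2 to C6) at O1–C2 and C5–C6, then C3–CH2; the stereocentre comes from ethyl (S)-3-hydroxybutanoate.
Forward, ring A is there from the first C–C bond, ring B is closed on it by dianion acylation and lactonisation, the acetyl group enters last, and its carbonyl then leads BCl3 to
the two ethers that must fall. No benzannulation, ynone or diene occurs; the pattern of ring A is fixed by symmetry and chelation, not by a cycloaddition; the enolisable aryl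
ketone does not exist while enolates are used; seven steps in all.

Key step: step 6

Remark: 1, 4 and 5 are taken as commercial. The (S) descriptor is the same in 1 and in the target, because the ranking O > CH2 > CH3 > H at the carbinol carbon never changes and no bond to that carbon is broken.

Step 1
Reactants: 1 ethyl (S)-3-hydroxybutanoate
Product: 2 ethyl (S)-3-(benzyloxy)butanoate
Conditions: benzyl 2,2,2-trichloroacetimidate (1.3 equiv), TfOH (5 mol%), CH2Cl2/cyclohexane 1:2, 0 °C → rt
Reagents that add atoms: benzyl 2,2,2-trichloroacetimidate, ClC(Cl)(Cl)C(=N)OCc1ccccc1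
Why: Acid-catalysed O-benzylation with a trichloroacetimidate (imidate alkylation) avoids the base that would cause retro-aldol cleavage or β-elimination of a β-hydroxy ester, and since only the O–H bond reacts, the (S) centre bought with 1 is kept.

Step 2
Reactants: 2 ethyl (S)-3-(benzyloxy)butanoate
Product: 3 (3S)-3-(benzyloxy)-N-methoxy-N-methylbutanamide
Conditions: MeNH(OMe)·HCl (1.5 equiv), i-PrMgCl (3.0 equiv), THF, −20 → 0 °C
Reagents that add atoms: N,O-dimethylhydroxylamine hydrochloride, CNOC.Cl
Why: The chloromagnesium amide made in the flask adds to the ester and the chelated adduct gives the amide only (Weinreb amide formation) at a temperature at which the β-benzyloxy group is not eliminated, and the stereocentre is not involved.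

Step 3
Reactants: 4 methyl acetoacetate; 5 3,4,5-trimethoxybenzyl chloride
Product: 6 methyl 3-oxo-2-[(3,4,5-trimethoxyphenyl)methyl]butanoate (racemic)
Conditions: 4 (1.5 equiv), NaH (1.4 equiv), THF, 0 °C; 5 (1.0 equiv), NaI (10 mol%), 50 °C
Reagents that add atoms: none
Why: Acetoacetic ester alkylation: the sodium enolate of 4, used in excess against dialkylation, displaces the benzylic chloride under iodide catalysis, and the new centre at C2, formed racemic, later becomes the sp2 carbon C3 of ring B.

Step 4
Reactants: 6 methyl 3-oxo-2-[(3,4,5-trimethoxyphenyl)methyl]butanoate; 3 (3S)-3-(benzyloxy)-N-methoxy-N-methylbutanamide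
Product: 8 methyl (7S)-7-(benzyloxy)-3,5-dioxo-2-[(3,4,5-trimethoxyphenyl)methyl]octanoate, via sodium lithium dianion 7 (not isolated)
Conditions: 6 (2.0 equiv), NaH (2.1 equiv), THF, 0 °C; n-BuLi (2.0 equiv), 0 °C; 3 (1.0 equiv), −78 → 0 °C; then 1 M HCl
Reagents that add atoms: none
Why: γ-Acylation of a β-keto ester dianion: the more basic terminal carbanion of 7 adds to the Weinreb amide, whose chelated tetrahedral adduct resists a second addition until work-up, which forms the C5–C6 bond of the future ring B, makes no stereocentre and leaves the carbinol carbon, β to the reacting carbonyl, untouched.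

Step 5
Reactants: 8 methyl (7S)-7-(benzyloxy)-3,5-dioxo-2-[(3,4,5-trimethoxyphenyl)methyl]octanoate
Product: 9 6-[(2S)-2-(benzyloxy)propyl]-4-hydroxy-3-[(3,4,5-trimethoxyphenyl)methyl]-2H-pyran-2-one
Conditions: DBU (2.0 equiv), toluene, 80 °C; then 1 M HCl
Reagents that add atoms: none
Why: DBU-mediated lactonisation of a 3,5-dioxo ester: the enolate oxygen on C5 attacks the methyl ester in a 6-exo-trig closure of the O1–C2 bond with loss of methanol, the product is held as the stable pyranolate, the stereogenic C2 of 8 becomes sp2, and the benzyloxy carbon, not α to any carbonyl, keeps its configuration.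

Step 6
Reactants: 9 6-[(2S)-2-(benzyloxy)propyl]-4-hydroxy-3-[(3,4,5-trimethoxyphenyl)methyl]-2H-pyran-2-one
Product: 12 3-[(2-acetyl-3,4,5-trimethoxyphenyl)methyl]-6-[(2S)-2-(benzyloxy)propyl]-4-hydroxy-2H-pyran-2-one, via pyranyl acetate 10 (not isolated), via C-acetylated pyranyl acetate 11 (not isolated)
Conditions: AcOH (5 equiv), (CF3CO)2O (5 equiv), H3PO4 (85%, 0.3 equiv), CH2Cl2, 0 °C → rt; then MeOH, rt
Reagents that add atoms: acetic acid, CC(=O)O
Why: Acetic acid and trifluoroacetic anhydride give acetyl trifluoroacetate, which first acetylates O4 of ring B (10) and then, under acid catalysis, delivers an acetylium ion to ring A by electrophilic aromatic substitution through a Wheland intermediate (11), after which methanol cleaves only the reactive enol acetate. The closest known reaction type is the Friedel–Crafts acetylation of 3,4,5-trimethoxytoluene and of 3,4,5-trimethoxyphenylacetic esters at the ring carbon next to the alkyl group, and the acylation of polymethoxybenzenes with mixed acetic trifluoroacetic anhydride. No ring is closed and no stereocentre is made; the (S) carbinol carbon is remote and carries a benzyl ether that is stable to trifluoroacetic acid. The selectivity needed is ring A over C5 of ring B and over the phenyl ring of the benzyl ether, and monoacetylation: ring A has three donor oxygens, ring B has just become an electron-poor enol acetate (which also disfavours loss of the benzylic C–C bond by ipso attack), the benzyl phenyl ring has no donor, and the first acetyl group deactivates ring A. Site selectivity within ring A does not arise, because the mirror plane through C1' and C4' makes C2' and C6' the same carbon, each ortho to one methoxy group and para to another.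

Step 7
Reactants: 12 3-[(2-acetyl-3,4,5-trimethoxyphenyl)methyl]-6-[(2S)-2-(benzyloxy)propyl]-4-hydroxy-2H-pyran-2-one
Product: 13 penicanesin D, 3-[(2-acetyl-3,4-dihydroxy-5-methoxyphenyl)methyl]-4-hydroxy-6-[(2S)-2-hydroxypropyl]-2H-pyran-2-one
Conditions: BCl3 (1 M in CH2Cl2, 6 equiv), C6HMe5 (3 equiv), CH2Cl2, −78 °C → rt; then MeOH, H2O
Reagents that add atoms: none
Why: Chelation-controlled Lewis-acid ether cleavage, of the kind known for 2,3,4-trimethoxybenzaldehyde going to its 2,3-dihydroxy-4-methoxy compound: boron bound to the acetyl C=O removes the methyl group of O3', the boron then bridges to the neighbouring O4' and removes its methyl group, and the resulting five-membered catechol borate is too weak a Lewis acid to reach O5', which is moreover conjugated para to the acetyl group, while the secondary benzyl ether ionises at low temperature to a benzyl cation that pentamethylbenzene traps; the C–O bond at the stereocentre is not broken.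

**Compound list**
1 | ethyl (S)-3-hydroxybutanoate | CCOC(=O)C[C@H](C)O | starting material
2 | ethyl (S)-3-(benzyloxy)butanoate | CCOC(=O)C[C@H](C)OCc1ccccc1 | intermediate
3 | (3S)-3-(benzyloxy)-N-methoxy-N-methylbutanamide | CON(C)C(=O)C[C@H](C)OCc1ccccc1 | intermediate
4 | methyl acetoacetate | COC(=O)CC(C)=O | starting material
5 | 3,4,5-trimethoxybenzyl chloride | COc1cc(CCl)cc(OC)c1OC | starting material
6 | methyl 3-oxo-2-[(3,4,5-trimethoxyphenyl)methyl]butanoate (racemic) | COC(=O)C(Cc1cc(OC)c(OC)c(OC)c1)C(C)=O | intermediate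
7 | sodium lithium dianion of 6 (deprotonated at C2 and C4) | COC(=O)[C-](Cc1cc(OC)c(OC)c(OC)c1)C(=O)[CH2-].[Na+].[Li+] | intermediate (not isolated)
8 | methyl (7S)-7-(benzyloxy)-3,5-dioxo-2-[(3,4,5-trimethoxyphenyl)methyl]octanoate (C2 epimers and enol forms) | COC(=O)C(Cc1cc(OC)c(OC)c(OC)c1)C(=O)CC(=O)C[C@H](C)OCc1ccccc1 | intermediate
9 | 6-[(2S)-2-(benzyloxy)propyl]-4-hydroxy-3-[(3,4,5-trimethoxyphenyl)methyl]-2H-pyran-2-one | COc1cc(Cc2c(O)cc(C[C@H](C)OCc3ccccc3)oc2=O)cc(OC)c1OC | intermediate
10 | 6-[(2S)-2-(benzyloxy)propyl]-2-oxo-3-[(3,4,5-trimethoxyphenyl)methyl]-2H-pyran-4-yl acetate | COc1cc(Cc2c(OC(C)=O)cc(C[C@H](C)OCc3ccccc3)oc2=O)cc(OC)c1OC | intermediate (not isolated)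
11 | 3-[(2-acetyl-3,4,5-trimethoxyphenyl)methyl]-6-[(2S)-2-(benzyloxy)propyl]-2-oxo-2H-pyran-4-yl acetate | COc1cc(Cc2c(OC(C)=O)cc(C[C@H](C)OCc3ccccc3)oc2=O)c(C(C)=O)c(OC)c1OC | intermediate (not isolated)
12 | 3-[(2-acetyl-3,4,5-trimethoxyphenyl)methyl]-6-[(2S)-2-(benzyloxy)propyl]-4-hydroxy-2H-pyran-2-one | COc1cc(Cc2c(O)cc(C[C@H](C)OCc3ccccc3)oc2=O)c(C(C)=O)c(OC)c1OC | intermediate
13 | penicanesin D, 3-[(2-acetyl-3,4-dihydroxy-5-methoxyphenyl)methyl]-4-hydroxy-6-[(2S)-2-hydroxypropyl]-2H-pyran-2-one | COc1cc(Cc2c(O)cc(C[C@H](C)O)oc2=O)c(C(C)=O)c(O)c1O | target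

Total step count: 7. Longest linear sequence: 6 steps (steps 1, 2, 4, 5, 6, 7).

**Steps most likely to fail**

Step 6 (acetylation of ring A). What may go wrong: acylation of ring B at C5, acid-induced loss of the benzyl ether, or ipso attack at C1' with loss of the benzylic C–C bond. The fallback replaces electrophilic acylation in strong acid by halogenation and cross-coupling. From 9, N-bromosuccinimide (1.0 equiv) in MeCN at −20 °C should brominate the same symmetry-equivalent carbon to give 6-[(2S)-2-(benzyloxy)propyl]-3-[(2-bromo-3,4,5-trimethoxyphenyl)methyl]-4-hydroxy-2H-pyran-2-one F1. Stille coupling with tributyl(1-ethoxyvinyl)stannane and Pd(PPh3)4 in toluene at 100 °C should give the enol ether 6-[(2S)-2-(benzyloxy)propyl]-3-{[2-(1-ethoxyethenyl)-3,4,5-trimethoxyphenyl]methyl}-4-hydroxy-2H-pyran-2-one F2, and 1 M HCl in THF should hydrolyse it to 12, where the route is rejoined.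

Step 7 (ether cleavage). What may go wrong: the relay of boron from O3' to O4' stalls at the monophenol, or forcing it begins to cleave the O5' ether. The fallback removes the second methyl group by oxidation instead of by Lewis acid. From 12, BCl3 (3 equiv) and C6HMe5 at −78 → 0 °C should stop at 3-[(2-acetyl-3-hydroxy-4,5-dimethoxyphenyl)methyl]-4-hydroxy-6-[(2S)-2-hydroxypropyl]-2H-pyran-2-one F3. NaIO4 in aqueous MeCN at 0 °C (Adler oxidative demethylation of a 2-methoxyphenol, whose only oxygenated ortho carbon here is C4') should give the ortho-quinone 3-[(2-acetyl-5-methoxy-3,4-dioxocyclohexa-1,5-dien-1-yl)methyl]-4-hydroxy-6-[(2S)-2-hydroxypropyl]-2H-pyran-2-one F4, and Na2S2O4 added to the same flask should reduce it to 13.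

Step 4 (dianion acylation). What may go wrong: the hindered, strongly basic dianion of the α-branched keto ester deprotonates the amide 3 instead of adding to it, with β-elimination of benzyl alcohol and return of 6. The fallback replaces the dianion by a neutral bis-silyl dienol ether. Ester 2 would be saponified (LiOH, THF/H2O) to (3S)-3-(benzyloxy)butanoic acid F5 and converted with (COCl)2 and catalytic DMF into (3S)-3-(benzyloxy)butanoyl chloride F6. Keto ester 6 would be silylated with Et3N and Me3SiCl to methyl 2-[(3,4,5-trimethoxyphenyl)methyl]-3-(trimethylsilyloxy)but-2-enoate F7, and then with LiN(i-Pr)2 and Me3SiCl at −78 °C to 1-methoxy-2-[(3,4,5-trimethoxyphenyl)methyl]-1,3-bis(trimethylsilyloxy)buta-1,3-diene F8. F8 and F6 in CH2Cl2 at −78 → 20 °C, followed by aqueous HCl, should give 8, where the route is rejoined.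

**Further compounds**
F1 | step 6 | 6-[(2S)-2-(benzyloxy)propyl]-3-[(2-bromo-3,4,5-trimethoxyphenyl)methyl]-4-hydroxy-2H-pyran-2-one | COc1cc(Cc2c(O)cc(C[C@H](C)OCc3ccccc3)oc2=O)c(Br)c(OC)c1OC
F2 | step 6 | 6-[(2S)-2-(benzyloxy)propyl]-3-{[2-(1-ethoxyethenyl)-3,4,5-trimethoxyphenyl]methyl}-4-hydroxy-2H-pyran-2-one | CCOC(=C)c1c(Cc2c(O)cc(C[C@H](C)OCc3ccccc3)oc2=O)cc(OC)c(OC)c1OC
F3 | step 7 | 3-[(2-acetyl-3-hydroxy-4,5-dimethoxyphenyl)methyl]-4-hydroxy-6-[(2S)-2-hydroxypropyl]-2H-pyran-2-one | COc1cc(Cc2c(O)cc(C[C@H](C)O)oc2=O)c(C(C)=O)c(O)c1OC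
F4 | step 7 | 3-[(2-acetyl-5-methoxy-3,4-dioxocyclohexa-1,5-dien-1-yl)methyl]-4-hydroxy-6-[(2S)-2-hydroxypropyl]-2H-pyran-2-one | COC1=CC(Cc2c(O)cc(C[C@H](C)O)oc2=O)=C(C(C)=O)C(=O)C1=O
F5 | step 4 | (3S)-3-(benzyloxy)butanoic acid | OC(=O)C[C@H](C)OCc1ccccc1
F6 | step 4 | (3S)-3-(benzyloxy)butanoyl chloride | ClC(=O)C[C@H](C)OCc1ccccc1
F7 | step 4 | methyl 2-[(3,4,5-trimethoxyphenyl)methyl]-3-(trimethylsilyloxy)but-2-enoate | COC(=O)C(Cc1cc(OC)c(OC)c(OC)c1)=C(C)O[Si](C)(C)C
F8 | step 4 | 1-methoxy-2-[(3,4,5-trimethoxyphenyl)methyl]-1,3-bis(trimethylsilyloxy)buta-1,3-diene | COC(O[Si](C)(C)C)=C(Cc1cc(OC)c(OC)c(OC)c1)C(=C)O[Si](C)(C)C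
A1 | direct plan | 2-(prop-2-yn-1-yl)malonyl dichloride | ClC(=O)C(CC#C)C(=O)Cl
A2 | direct plan | (S)-{[4-(benzyloxy)pent-1-en-2-yl]oxy}trimethylsilane | C=C(O[Si](C)(C)C)C[C@H](C)OCc1ccccc1
A3 | direct plan | 6-[(2S)-2-(benzyloxy)propyl]-4-hydroxy-3-(prop-2-yn-1-yl)-2H-pyran-2-one | C#CCc1c(O)cc(C[C@H](C)OCc2ccccc2)oc1=O
A4 | direct plan | 4-(benzyloxy)-6-[(2S)-2-(benzyloxy)propyl]-3-(4-oxopent-2-yn-1-yl)-2H-pyran-2-one | CC(=O)C#CCc1c(OCc2ccccc2)cc(C[C@H](C)OCc2ccccc2)oc1=O
A5 | direct plan | 2-(benzyloxy)-1,3-dimethoxy-1-(trimethylsilyloxy)buta-1,3-diene | C=C(OC)C(OCc1ccccc1)=C(OC)O[Si](C)(C)C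
A6 | direct plan | 3-{[2-acetyl-4-(benzyloxy)-3-hydroxy-5-methoxyphenyl]methyl}-4-(benzyloxy)-6-[(2S)-2-(benzyloxy)propyl]-2H-pyran-2-one | COc1cc(Cc2c(OCc3ccccc3)cc(C[C@H](C)OCc3ccccc3)oc2=O)c(C(C)=O)c(O)c1OCc1ccccc1
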